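**Plan**
- **Cuts:** the fourteen benzyl ethers go first. Ring F (O1L, C2L, C3L, C4L, C4aL, C8aL; suffix L = lower unit) is then cut at O1L–C2L and C3L–C4L in one retro-hetero-Diels–Alder operation. After that come C4L–C4aL, the interflavan bond C4–C8L and the upper ester C–O bond.
- **Enabling feature:** C4L is a bare CH2 on C4aL, ortho to the oxygen-bearing C8aL of phloroglucinol ring D, which makes a latent o-quinone methide. C2L and C3L carry a para-oxygenated aryl (ring E) and an acyloxy group cis to each other, which makes a latent (Z)-2-arylvinyl gallate.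
- **Forward order:** rings A, B and C come intact from (−)-epicatechin. Ring D is joined to C4 as 3,5-bis(benzyloxy)phenol, ortho to its only free OH (the future O1L). One carbon is placed at the other ortho position. Ring F is closed last and brings in ring E and the second gallate.
- **Stereochemistry:** C2 and C3 come from epicatechin. C4 is set by β-face attack anti to the 3-acyloxy group. C2L and C3L become cis from the Z-alkene, and their absolute sense comes from a chiral phosphoric acid.
- **Helpers:** the benzylic OH on C4L leaves as water in the key step, and the benzyl ethers leave in the final hydrogenolysis.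

Key step: step 9

Assumption: TRIP is taken as whichever antipode offers the alkene face leading to (2R,3R) in ring F; no precedent with an unsubstituted methide carbon fixes the sense of induction.

**Step 1**
Reactants: 1 (−)-epicatechin
Product: 2 5,7,3',4'-tetra-O-benzyl-(−)-epicatechin
Conditions: BnBr (4.2 equiv), K2CO3, DMF, Ar, 0 °C to rt
Reagents that add atoms: benzyl bromide, BrCc1ccccc1
Why: Williamson etherification in which carbonate deprotonates only the four phenols and not the secondary 3-OH, and under argon at or below room temperature C2 and C3 are not touched.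

**Step 2**
Reactants: 2 5,7,3',4'-tetra-O-benzyl-(−)-epicatechin
Product: 3 4β-(2-ethoxyethoxy)-5,7,3',4'-tetra-O-benzyl-(−)-epicatechin
Conditions: DDQ, 2-ethoxyethanol, CH2Cl2, rt
Reagents that add atoms: 2-ethoxyethanol, CCOCCO
Why: Oxidative benzylic C–H alkoxylation in which DDQ takes hydride from C4, activated by the 5,7-dibenzyloxy ring A, and the alcohol adds to the cation from the β face, anti to the quasi-axial 3-OH, so that C4 is set 3,4-trans.

**Step 3**
Reactants: 3 4β-(2-ethoxyethoxy)-5,7,3',4'-tetra-O-benzyl-(−)-epicatechin; 4 3,4,5-tris(benzyloxy)benzoic acid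
Product: 5 4β-(2-ethoxyethoxy)-5,7,3',4'-tetra-O-benzyl-(−)-epicatechin 3-O-(tri-O-benzylgallate)
Conditions: DCC, DMAP (cat.), CH2Cl2, rt
Reagents that add atoms: none
Why: Steglich esterification of the hindered axial 3-OH with DMAP as acyl carrier, under neutral conditions that leave the labile 4-ether and all stereocentres untouched.

**Step 4**
Reactants: 5 4β-(2-ethoxyethoxy)-5,7,3',4'-tetra-O-benzyl-(−)-epicatechin 3-O-(tri-O-benzylgallate); 6 3,5-bis(benzyloxy)phenol
Product: 7 4β-[2-hydroxy-4,6-bis(benzyloxy)phenyl]-5,7,3',4'-tetra-O-benzyl-(−)-epicatechin 3-O-(tri-O-benzylgallate)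
Conditions: 6 (3 equiv), TMSOTf (10 mol%), CH2Cl2, −78 to −40 °C
Reagents that add atoms: none
Why: Lewis acid promoted flavan-4-yl Friedel–Crafts alkylation in which loss of the 4-alkoxy group gives a cation stabilised by ring A and shielded on its α face by the 3-galloyloxy group, so the arene adds from the β face (3,4-trans) through a carbon ortho to the free OH rather than through the more crowded carbon between the two benzyloxy groups.

**Step 5**
Reactants: 7 4β-[2-hydroxy-4,6-bis(benzyloxy)phenyl]-5,7,3',4'-tetra-O-benzyl-(−)-epicatechin 3-O-(tri-O-benzylgallate)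
Product: 8 4β-[3-formyl-2-hydroxy-4,6-bis(benzyloxy)phenyl]-5,7,3',4'-tetra-O-benzyl-(−)-epicatechin 3-O-(tri-O-benzylgallate)
Conditions: MgCl2, Et3N, (CH2O)n, THF, reflux
Reagents that add atoms: paraformaldehyde (as formaldehyde), C=O
Why: Casnati–Skattebøl ortho-formylation in which the magnesium phenoxide delivers coordinated formaldehyde only to an ortho carbon, of which just C4aL is free, and a second formaldehyde oxidises the benzylic alkoxide by hydride transfer, while the ester and the benzyl ethers are inert.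

**Step 6**
Reactants: 8 4β-[3-formyl-2-hydroxy-4,6-bis(benzyloxy)phenyl]-5,7,3',4'-tetra-O-benzyl-(−)-epicatechin 3-O-(tri-O-benzylgallate)
Product: 9 4β-[2-hydroxy-3-(hydroxymethyl)-4,6-bis(benzyloxy)phenyl]-5,7,3',4'-tetra-O-benzyl-(−)-epicatechin 3-O-(tri-O-benzylgallate)
Conditions: NaBH4, THF–MeOH, −20 to 0 °C; pH 7 buffer; used at once
Reagents that add atoms: none
Why: Chemoselective borohydride reduction of the aldehyde beside an aryl ester, in which low temperature and a neutral quench hold back loss of borate to the methide and a second hydride transfer.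

**Step 7**
Reactants: 10 3,4-bis(benzyloxy)benzaldehyde
Product: 11 1,2-bis(benzyloxy)-4-ethynylbenzene
Conditions: dimethyl (1-diazo-2-oxopropyl)phosphonate, K2CO3, MeOH, rt
Reagents that add atoms: dimethyl (1-diazo-2-oxopropyl)phosphonate (Ohira–Bestmann reagent), COP(=O)(OC)C(=[N+]=[N-])C(C)=O
Why: Seyferth–Gilbert homologation in the Ohira–Bestmann variant, in which the deacetylated diazophosphonate anion olefinates the non-enolisable aldehyde and loss of nitrogen with a 1,2-hydrogen shift gives the terminal alkyne.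

**Step 8**
Reactants: 11 1,2-bis(benzyloxy)-4-ethynylbenzene; 4 3,4,5-tris(benzyloxy)benzoic acid
Product: 12 (Z)-2-[3,4-bis(benzyloxy)phenyl]ethenyl 3,4,5-tris(benzyloxy)benzoate
Conditions: Ru(2-methylallyl)2(dppb) (2 mol%), toluene, 50 °C
Reagents that add atoms: none
Why: Ruthenium-catalysed anti-Markovnikov hydro-acyloxylation of a terminal arylalkyne, in which the carboxylate attacks the α carbon of a ruthenium vinylidene and protonolysis of the alkenyl–ruthenium bond leaves ester oxygen and aryl group cis (Z).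

**Step 9**
Reactants: 9 4β-[2-hydroxy-3-(hydroxymethyl)-4,6-bis(benzyloxy)phenyl]-5,7,3',4'-tetra-O-benzyl-(−)-epicatechin 3-O-(tri-O-benzylgallate); 12 (Z)-2-[3,4-bis(benzyloxy)phenyl]ethenyl 3,4,5-tris(benzyloxy)benzoate
Product: 14 tetradeca-O-benzyl-3,3'-di-O-galloylprocyanidin B2, via ring-D o-quinone methide 13 (not isolated)
Conditions: TRIP [3,3'-bis(2,4,6-triisopropylphenyl)-1,1'-binaphthyl-2,2'-diyl hydrogen phosphate] (10 mol%, the antipode that furnishes (2R,3R) in ring F), 4 Å MS, toluene, −20 °C; 9 added slowly to 12 (2 equiv)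
Reagents that add atoms: none
Why: Proposed new method: the acid protonates the benzylic hydroxyl of 9, water leaves with the push of O1L and of the two benzyloxy groups of ring D, and the o-quinone methide 13 stays hydrogen-bonded through O1L to the chiral phosphate while the electron-rich alkene of 12 takes it up in an inverse-electron-demand hetero-Diels–Alder reaction. The closest known reaction type is the chiral Brønsted acid catalysed [4+2] cycloaddition of o-quinone methides, made in situ from o-hydroxybenzyl alcohols, with styrenes to give 2-arylchromans; new here are the unsubstituted methide carbon, a (Z)-2-arylvinyl ester as the 2π partner and the stereogenic substituent next to O1L. Ring F is closed by an intermolecular suprafacial [4π+2π] annulation that makes C4L–C3L slightly ahead of O1L–C2L, so no separate cyclisation is needed. C2L and C3L become cis because aryl and acyloxy group are cis on the alkene and both bonds form on one alkene face before C2L–C3L can rotate, which is why a weak acid, an apolar solvent and a low temperature are chosen; their absolute configuration (2R,3R) is set by the chiral pocket of the phosphate, which decides the alkene face offered to 13, with the 4β-flavanyl group on C8L as a second element. The orientation is secured by the substrate, since the para-benzyloxy group of ring E makes the acyloxy-bearing carbon the nucleophilic terminus (the enol oxygen is cross-conjugated with the galloyl carbonyl) and this carbon attacks the methide carbon C4L. The 4→8 connectivity is secured because O1L is the only free oxygen of ring D, so the methide cannot form towards the oxygen on C5L.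

**Step 10**
Reactants: 14 tetradeca-O-benzyl-3,3'-di-O-galloylprocyanidin B2
Product: 15 3,3'-di-O-galloylprocyanidin B2
Conditions: H2 (1 atm), Pd(OH)2/C, THF–MeOH–H2O, rt
Reagents that add atoms: none
Why: Global hydrogenolysis of fourteen aryl benzyl ethers under neutral conditions, which spares the two gallate esters, the cyclic benzylic C2–O1 bonds and the interflavan bond and touches no stereocentre.

**Compound list**
1 | (−)-epicatechin | O[C@@H]1Cc2c(O)cc(O)cc2O[C@@H]1c1ccc(O)c(O)c1 | starting material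
2 | 5,7,3',4'-tetra-O-benzyl-(−)-epicatechin | O[C@@H]1Cc2c(OCc3ccccc3)cc(OCc3ccccc3)cc2O[C@@H]1c1ccc(OCc2ccccc2)c(OCc2ccccc2)c1 | intermediate
3 | 4β-(2-ethoxyethoxy)-5,7,3',4'-tetra-O-benzyl-(−)-epicatechin (2,3-cis, 3,4-trans) | O[C@@H]1[C@@H](OCCOCC)c2c(OCc3ccccc3)cc(OCc3ccccc3)cc2O[C@@H]1c1ccc(OCc2ccccc2)c(OCc2ccccc2)c1 | intermediate
4 | 3,4,5-tris(benzyloxy)benzoic acid | OC(=O)c1cc(OCc2ccccc2)c(OCc2ccccc2)c(OCc2ccccc2)c1 | starting material
5 | 4β-(2-ethoxyethoxy)-5,7,3',4'-tetra-O-benzyl-(−)-epicatechin 3-O-(tri-O-benzylgallate) | O=C(O[C@@H]1[C@@H](OCCOCC)c2c(OCc3ccccc3)cc(OCc3ccccc3)cc2O[C@@H]1c1ccc(OCc2ccccc2)c(OCc2ccccc2)c1)c1cc(OCc2ccccc2)c(OCc2ccccc2)c(OCc2ccccc2)c1 | intermediate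
6 | 3,5-bis(benzyloxy)phenol | Oc1cc(OCc2ccccc2)cc(OCc2ccccc2)c1 | starting material
7 | 4β-[2-hydroxy-4,6-bis(benzyloxy)phenyl]-5,7,3',4'-tetra-O-benzyl-(−)-epicatechin 3-O-(tri-O-benzylgallate) | O=C(O[C@@H]1[C@@H](c2c(OCc3ccccc3)cc(OCc3ccccc3)cc2O)c2c(OCc3ccccc3)cc(OCc3ccccc3)cc2O[C@@H]1c1ccc(OCc2ccccc2)c(OCc2ccccc2)c1)c1cc(OCc2ccccc2)c(OCc2ccccc2)c(OCc2ccccc2)c1 | intermediate
8 | 4β-[3-formyl-2-hydroxy-4,6-bis(benzyloxy)phenyl]-5,7,3',4'-tetra-O-benzyl-(−)-epicatechin 3-O-(tri-O-benzylgallate) | O=C(O[C@@H]1[C@@H](c2c(OCc3ccccc3)cc(OCc3ccccc3)c(C=O)c2O)c2c(OCc3ccccc3)cc(OCc3ccccc3)cc2O[C@@H]1c1ccc(OCc2ccccc2)c(OCc2ccccc2)c1)c1cc(OCc2ccccc2)c(OCc2ccccc2)c(OCc2ccccc2)c1 | intermediate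
9 | 4β-[2-hydroxy-3-(hydroxymethyl)-4,6-bis(benzyloxy)phenyl]-5,7,3',4'-tetra-O-benzyl-(−)-epicatechin 3-O-(tri-O-benzylgallate) | O=C(O[C@@H]1[C@@H](c2c(OCc3ccccc3)cc(OCc3ccccc3)c(CO)c2O)c2c(OCc3ccccc3)cc(OCc3ccccc3)cc2O[C@@H]1c1ccc(OCc2ccccc2)c(OCc2ccccc2)c1)c1cc(OCc2ccccc2)c(OCc2ccccc2)c(OCc2ccccc2)c1 | intermediate
10 | 3,4-bis(benzyloxy)benzaldehyde | O=Cc1ccc(OCc2ccccc2)c(OCc2ccccc2)c1 | starting material
11 | 1,2-bis(benzyloxy)-4-ethynylbenzene | C#Cc1ccc(OCc2ccccc2)c(OCc2ccccc2)c1 | intermediate
12 | (Z)-2-[3,4-bis(benzyloxy)phenyl]ethenyl 3,4,5-tris(benzyloxy)benzoate | O=C(O/C=C\c1ccc(OCc2ccccc2)c(OCc2ccccc2)c1)c1cc(OCc2ccccc2)c(OCc2ccccc2)c(OCc2ccccc2)c1 | intermediate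
13 | o-quinone methide of 9 (ring D as 6-methylenecyclohexa-2,4-dienone, C8aL=O and C4aL=CH2) | O=C(O[C@@H]1[C@@H](C2=C(OCc3ccccc3)C=C(OCc3ccccc3)C(=C)C2=O)c2c(OCc3ccccc3)cc(OCc3ccccc3)cc2O[C@@H]1c1ccc(OCc2ccccc2)c(OCc2ccccc2)c1)c1cc(OCc2ccccc2)c(OCc2ccccc2)c(OCc2ccccc2)c1 | intermediate
14 | tetradeca-O-benzyl-3,3'-di-O-galloylprocyanidin B2 | O=C(O[C@@H]1[C@@H](c2c(OCc3ccccc3)cc(OCc3ccccc3)c3c2O[C@H](c2ccc(OCc4ccccc4)c(OCc4ccccc4)c2)[C@H](OC(=O)c2cc(OCc4ccccc4)c(OCc4ccccc4)c(OCc4ccccc4)c2)C3)c2c(OCc3ccccc3)cc(OCc3ccccc3)cc2O[C@@H]1c1ccc(OCc2ccccc2)c(OCc2ccccc2)c1)c1cc(OCc2ccccc2)c(OCc2ccccc2)c(OCc2ccccc2)c1 | intermediate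
15 | 3,3'-di-O-galloylprocyanidin B2 | O=C(O[C@@H]1[C@@H](c2c(O)cc(O)c3c2O[C@H](c2ccc(O)c(O)c2)[C@H](OC(=O)c2cc(O)c(O)c(O)c2)C3)c2c(O)cc(O)cc2O[C@@H]1c1ccc(O)c(O)c1)c1cc(O)c(O)c(O)c1 | target

**Step count**
Total step count: 10. Longest linear sequence: 8 steps (1, 2, 3, 4, 5, 6, 9, 10).

**Steps most likely to fail**

**Step 9.**
- *What may go wrong:* poor facial selectivity on the alkene if acid and resident flavanyl group are mismatched. The alkene geometry may be lost through a stepwise cationic pathway that lets C2L–C3L rotate. The orientation may reverse, or the methide may self-condense.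
- *Fallback (known chemistry):* ring F is not built but brought in intact.
  - Steglich esterification of 2 with 4 (DCC, DMAP, CH2Cl2) gives 5,7,3',4'-tetra-O-benzyl-(−)-epicatechin 3-O-(tri-O-benzylgallate) F1.
  - This, in excess, is condensed with electrophile 5 under TMSOTf in CH2Cl2 at −78 °C. This is a flavan-4-yl Friedel–Crafts alkylation at C8, with β-face attack anti to the 3-acyloxy group.
  - The fallback sets out from 2 and 5 and comes back to the route at 14.

**Step 4.**
- *What may go wrong:* attack through the carbon para to the free OH, O-alkylation of the phenol, or a second alkylation of the product.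
- *Fallback:* the regiochemical question is removed with a symmetric nucleophile and the oxygens are differentiated later.
  - Compound 5 is condensed with excess phloroglucinol (BF3·OEt2, THF–CH2Cl2, 0 °C) to give the 4β-(2,4,6-trihydroxyphenyl) adduct F2, which has only one kind of free ring carbon.
  - Vilsmeier–Haack formylation (POCl3, DMF, then water) gives the 4β-(3-formyl-2,4,6-trihydroxyphenyl) adduct F3.
  - Benzylation with two equivalents of BnBr and K2CO3 in acetone etherifies the two accessible hydroxyls. It spares the hydroxyl that is chelated to the aldehyde and flanked by the flavanyl group.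
  - The fallback sets out from 5 and comes back at 8.

**Step 6.**
- *What may go wrong:* over-reduction through premature loss of borate to the methide, and self-condensation of the electron-rich o-hydroxybenzyl alcohol on handling.
- *Fallback:* hydride and aldehyde are avoided, and the carbon is brought in at the alcohol oxidation level inside a storable temporary ring.
  - Compound 7 is heated with PhB(OH)2, paraformaldehyde and catalytic propionic acid in toluene with water separation (boronate-templated ortho-hydroxymethylation). This gives the 2-phenyl-4H-1,3,2-benzodioxaborin F4.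
  - Just before the key step, F4 is opened by transesterification with propane-1,3-diol in THF at rt.
  - The fallback sets out from 7 and comes back at 9.

**Further compounds**
F1 | step 9 | 5,7,3',4'-tetra-O-benzyl-(−)-epicatechin 3-O-(tri-O-benzylgallate) | O=C(O[C@@H]1Cc2c(OCc3ccccc3)cc(OCc3ccccc3)cc2O[C@@H]1c1ccc(OCc2ccccc2)c(OCc2ccccc2)c1)c1cc(OCc2ccccc2)c(OCc2ccccc2)c(OCc2ccccc2)c1
F2 | step 4 | 4β-(2,4,6-trihydroxyphenyl)-5,7,3',4'-tetra-O-benzyl-(−)-epicatechin 3-O-(tri-O-benzylgallate) | O=C(O[C@@H]1[C@@H](c2c(O)cc(O)cc2O)c2c(OCc3ccccc3)cc(OCc3ccccc3)cc2O[C@@H]1c1ccc(OCc2ccccc2)c(OCc2ccccc2)c1)c1cc(OCc2ccccc2)c(OCc2ccccc2)c(OCc2ccccc2)c1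
F3 | step 4 | 4β-(3-formyl-2,4,6-trihydroxyphenyl)-5,7,3',4'-tetra-O-benzyl-(−)-epicatechin 3-O-(tri-O-benzylgallate) | O=C(O[C@@H]1[C@@H](c2c(O)cc(O)c(C=O)c2O)c2c(OCc3ccccc3)cc(OCc3ccccc3)cc2O[C@@H]1c1ccc(OCc2ccccc2)c(OCc2ccccc2)c1)c1cc(OCc2ccccc2)c(OCc2ccccc2)c(OCc2ccccc2)c1
F4 | step 6 | 4β-[5,7-bis(benzyloxy)-2-phenyl-4H-1,3,2-benzodioxaborin-8-yl]-5,7,3',4'-tetra-O-benzyl-(−)-epicatechin 3-O-(tri-O-benzylgallate) | O=C(O[C@@H]1[C@@H](c2c(OCc3ccccc3)cc(OCc3ccccc3)c3COB(c4ccccc4)Oc23)c2c(OCc3ccccc3)cc(OCc3ccccc3)cc2O[C@@H]1c1ccc(OCc2ccccc2)c(OCc2ccccc2)c1)c1cc(OCc2ccccc2)c(OCc2ccccc2)c(OCc2ccccc2)c1
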